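(The earlier runs and the new flask are calculated with constants of no real substance.)

common to all: electrophile 0.11 M
- south-east: free base 0.11 M; protonated nucleophile 0.22 M; the very flask that is asked about, followed so far
- flask: free base 0.110 M; protonated nucleophile 0.220 M; time 1.0 h
- south-east (time / min: electrophile / %, target / %): 1.00: 93, 3; 2.00: 82, 15; 3.00: 82, 15; 4.00: 77, 18; 5.00: 74, 25

(readings scatter by 2 percentage points)
- part of the electrophile that has reacted at 1.0 h
- share of free nucleophile in free nucleophile and protonated nucleophile together, at 1.0 h
- the earlier runs do not show how much of nucleophile is bound; that part of a forecast is a guess

1. We start from the one constant the south-east run offers, which is this flask followed so far. Its electrophile reads 74% at 5.00 min. If electrophile and free nucleophile fall together, that reading gives a constant of 4.22 h⁻¹ in fractions of the charge.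

2. Fastest rung, which we assume: before the first reading at 1.00 min, the free base has taken protons from the protonated nucleophile. Per unit of electrophile, this flask holds a cover, the base equivalents, of 1.00, and a stock of protonated nucleophile of 2.00.

3. Middle rung: substitution has the time scale 14.2 min, shorter than the asked 1.0 h. So we reckon 80.8% reacted.

4. Last rung, the protons: each substitution uses one free nucleophile and sets one proton free. If that proton binds a second nucleophile, a reacted part c leaves free nucleophile of cover minus twice c, which reaches zero at c = 50.0%, below our reckoned part. So our reckoning assumes instead that every released proton is carried off: free nucleophile is then cover minus c, out of stock minus c, and it falls together with electrophile as in step 1. On that assumption our free share is 16.1%.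

The forecast says 80% (62% to 95%) and, differing from our share, 9% (2% to 25%), adding "though a neutral pathway would raise it".

The flask gives 84.3% reacted and a free share of 36.0%, above the forecast's range.

    acid set free + free base ⇌ salt of the base, settled at all times (K = 85700 L mol⁻¹)
    acid set free → by-product carried off (k = 0.00340 s⁻¹)
    nucleophile ⇌ dormant form (K = 0.510, k = 7.38 × 10⁻⁴ s⁻¹)
    nucleophile + acid set free ⇌ protonated nucleophile, settled at all times (K = 250 L mol⁻¹)
    2 electrophile → homo dimer (k = 1.64 × 10⁻⁵ L mol⁻¹ s⁻¹)
    electrophile + nucleophile → acid set free + target (k = 0.0128 L mol⁻¹ s⁻¹)

With 84.3% reacted, this flask stands past the 50.0% of step 4, and its by-product carried off, at 0.126 M, is 1.14 of the electrophile charge, above its reacted part. The neighbouring flask, charged with 0.44 M of electrophile, has a cover of 0.250, so its balance with bound protons reaches zero at 12.5%. That neighbouring flask has reacted 46.2%, with by-product carried off at 0.274 M, and it holds a free share of 25.9%.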